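Guaiane numbering is used: five-membered ring C1–C5 (C3=C4, C15 on C4), seven-membered ring C1, C10, C9, C8, C7, C6, C5. Everything rests on cutting C6–C7: the segment C14–C10(O)–C9–C8–C7 of the seven-membered ring, with the isopropenyl group on C7, is the carbon chain of (S)-linalool. One aluminium-promoted intramolecular ene reaction between the prenyl terminus and a 2-methylenecyclopentanone closes the seven-membered ring, sets C7 and unveils the isopropenyl group. Its precursor is a 3-substituted 2-methylenecyclopentanone carrying the silylated linalool chain, with C1 fixed beforehand by desymmetrising a cyclobutanone; the C4 ketone then delivers C3=C4 and C15.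

Key step: step 9

Remark 1: (S)-linalool of high enantiomeric purity is taken as a commercial material; C10 is never touched, so its purity is carried through to the target.
Remark 2: the sense of induction in step 5 is assigned by analogy with simpler 3-substituted cyclobutanones; should the (R,R)-amide give mainly the ring epimer of 8, the (S,S)-amide is used, and the minor epimer, a diastereomer, is removed by chromatography at 10 or 14.

Step 1
Reactants: 1 (S)-linalool
Product: 2 {[(3S)-3,7-dimethylocta-1,6-dien-3-yl]oxy}(triethyl)silane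
Conditions: Et3SiOTf, 2,6-lutidine, CH2Cl2, −78 → 0 °C
Reagents that add atoms: triethylsilyl trifluoromethanesulfonate, CC[Si](CC)(CC)OS(=O)(=O)C(F)(F)F
Why: Silyl ether formation with the silyl triflate and a hindered pyridine base should protect the tertiary allylic alcohol without ionising its C–O bond; no stereocentre is touched.

Step 2
Reactants: 2 {[(3S)-3,7-dimethylocta-1,6-dien-3-yl]oxy}(triethyl)silane
Product: 3 {[(3S)-6-bromo-7-methoxy-3,7-dimethyloct-1-en-3-yl]oxy}(triethyl)silane (both C6 epimers)
Conditions: N-bromosuccinimide, NaHCO3, MeOH, 0 °C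
Reagents that add atoms: N-bromosuccinimide, O=C1CCC(=O)N1Br; methanol, CO
Why: Bromomethoxylation (bromonium formation with Markovnikov capture by methanol) should occur only at the electron-rich trisubstituted alkene, the vinyl group next to the silyloxy-bearing quaternary carbon being deactivated, and masks that alkene as a β-bromo ether; the C–Br centre forms as both epimers, which is of no consequence because step 4 removes it.

Step 3
Reactants: 3 {[(3S)-6-bromo-7-methoxy-3,7-dimethyloct-1-en-3-yl]oxy}(triethyl)silane; 4 trichloroacetyl chloride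
Product: 5 3-[(2S)-5-bromo-6-methoxy-6-methyl-2-(triethylsilyloxy)heptan-2-yl]-2,2-dichlorocyclobutan-1-one (epimers at ring C3 and at the C–Br carbon)
Conditions: Zn–Cu couple, POCl3, Et2O, 15–25 °C (4 added slowly)
Reagents that add atoms: none
Why: Ketene–alkene [2+2] cycloaddition of dichloroketene, made in the flask by zinc dechlorination of 4, should add to the only remaining alkene with the carbonyl carbon on the terminal CH2 and CCl2 on the inner carbon, while the unactivated alkyl bromide and the ethers are inert; the new ring centre forms as both epimers because the methyl and methylene groups on C10 do not differentiate the faces, and it is erased in step 4.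

Step 4
Reactants: 5 3-[(2S)-5-bromo-6-methoxy-6-methyl-2-(triethylsilyloxy)heptan-2-yl]-2,2-dichlorocyclobutan-1-one
Product: 7 3-[(2S)-6-methyl-2-(triethylsilyloxy)hept-5-en-2-yl]cyclobutan-1-one, via dechlorinated bromo ether 6 (not isolated)
Conditions: Zn dust, NH4Cl, EtOH, 20 °C, then reflux
Reagents that add atoms: none
Why: Zinc reduction of the α,α-dichloro ketone followed on warming by Boord elimination of the β-bromo ether should give one cyclobutanone in which the side-chain-bearing ring carbon is no longer a stereocentre, so that all isomers of 5 converge and the trisubstituted alkene is restored.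

Step 5
Reactants: 7 3-[(2S)-6-methyl-2-(triethylsilyloxy)hept-5-en-2-yl]cyclobutan-1-one
Product: 8 triethyl({(2S)-6-methyl-2-[(1S)-3-(trimethylsilyloxy)cyclobut-2-en-1-yl]hept-5-en-2-yl}oxy)silane
Conditions: LiN[(R)-CH(CH3)Ph]2 (from the amine and n-BuLi), Me3SiCl (present from the start), THF, −100 °C
Reagents that add atoms: chlorotrimethylsilane, C[Si](C)(C)Cl
Why: Desymmetrising deprotonation of a 3-substituted cyclobutanone by a C2-symmetric chiral lithium amide with internal silyl chloride quench should select one of the two α-methylene groups, which decides which α-carbon becomes C5 and so sets C1 under reagent control, the remote C10 centre exerting little bias.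

Step 6
Reactants: 8 triethyl({(2S)-6-methyl-2-[(1S)-3-(trimethylsilyloxy)cyclobut-2-en-1-yl]hept-5-en-2-yl}oxy)silane
Product: 9 (2R,3R)-2-chloro-3-[(2S)-6-methyl-2-(triethylsilyloxy)hept-5-en-2-yl]cyclobutan-1-one
Conditions: N-chlorosuccinimide, NaHCO3, THF, −78 → 0 °C
Reagents that add atoms: N-chlorosuccinimide, O=C1CCC(=O)N1Cl
Why: Electrophilic α-chlorination of the silyl enol ether should place chlorine on the future C5, anti to the bulky substituent on C1 (trans), far faster than any reaction at the trisubstituted alkene; this C–Cl centre only marks the position and is removed in step 8.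

Step 7
Reactants: 9 (2R,3R)-2-chloro-3-[(2S)-6-methyl-2-(triethylsilyloxy)hept-5-en-2-yl]cyclobutan-1-one
Product: 10 (2R,3R)-2-chloro-3-[(2S)-6-methyl-2-(triethylsilyloxy)hept-5-en-2-yl]cyclopentan-1-one
Conditions: CH2N2, Et2O (trace MeOH), 0 °C
Reagents that add atoms: diazomethane, C=[N+]=[N-]
Why: Diazomethane ring expansion of the strained α-chloro ketone should insert CH2 (C3) between the carbonyl and the unsubstituted α-carbon, because the electron-poor chlorine-bearing carbon does not migrate, and leaves C1 and C5 unchanged.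

Step 8
Reactants: 10 (2R,3R)-2-chloro-3-[(2S)-6-methyl-2-(triethylsilyloxy)hept-5-en-2-yl]cyclopentan-1-one
Product: 14 (3S)-2-methylidene-3-[(2S)-6-methyl-2-(triethylsilyloxy)hept-5-en-2-yl]cyclopentan-1-one, via lithium enolate 11 (not isolated), via Mannich base 12 (not isolated), via trimethylammonium iodide 13 (not isolated)
Conditions: Me2CuLi (from MeLi and CuI), Et2O, −78 → −30 °C; CH2=NMe2+ I−, THF, −78 → 20 °C; MeI, 20 °C; aq NaHCO3, CH2Cl2, 20 °C
Reagents that add atoms: dimethyl(methylidene)ammonium iodide, C=[N+](C)C.[I-]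
Why: Reductive cleavage of the C–Cl bond by the cuprate should give the C4–C5 enolate regiospecifically, Mannich aminomethylation then puts C6 on C5, and quaternisation followed by base-induced β-elimination of trimethylamine gives the exocyclic enone with C1 untouched.

Step 9
Reactants: 14 (3S)-2-methylidene-3-[(2S)-6-methyl-2-(triethylsilyloxy)hept-5-en-2-yl]cyclopentan-1-one
Product: 16 (1S,5R,7S,10S)-10-(triethylsilyloxy)-15-norguai-11-en-4-one (trans-fused), via cis-fused C5-epimeric ketone 15 (not isolated)
Conditions: Me2AlCl (2 equiv), CH2Cl2, −78 → 0 °C; cold 1 M HCl; then DBU (cat.), CH2Cl2, 20 °C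
Reagents that add atoms: none
Why: Me2AlCl binds the C4 carbonyl of the s-cis enone and makes the exocyclic C6 electrophilic; the less substituted carbon C7 of the trisubstituted alkene bonds to C6 while positive charge builds at C11, and a hydrogen of a C11 methyl group passes to the aluminium enolate, which leaves the isopropenyl group and the C4 ketone; this is a Lewis-acid-promoted intramolecular ene reaction of a 1,7-diene with an enone enophile, close to cation–olefin cyclisation and to carbonyl-ene closures promoted by alkylaluminium chlorides. The seven-membered ring C1, C10, C9, C8, C7, C6, C5 closes with both enone carbons C5 and C6 inside the new ring (endo for the enone) and C11 outside it (exo for the ene alkene). C7 should be set by a chair-like transition state in which C9 lies anti to C2 across C1–C10, the C10 methyl is axial, the silyloxy group equatorial and the developing C11 centre pseudoequatorial, so that isopropenyl ends cis to C14; C5 is protonated without control and is then equilibrated by DBU through the enol to the trans-fused ketone, the trans-2,3-dialkylcyclopentanone being expected to be the more stable. The step needs regioselectivity (C7 and not C11 to C6), chemoselectivity for the ene product over hetero-Diels–Alder closure (enone oxygen to C11), chloride capture and oxa-Michael addition, and face selectivity at C7. These rest on the Markovnikov polarisation of the trisubstituted alkene, on Me2AlCl acting as proton scavenger at low temperature, on the silyl ether at C10 and on the quaternary C10, which folds the chain toward C6.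

Step 10
Reactants: 16 (1S,5R,7S,10S)-10-(triethylsilyloxy)-15-norguai-11-en-4-one
Product: 18 (1S,5R,7S,10S)-10-(triethylsilyloxy)-15-norguaia-3,11-dien-4-yl trifluoromethanesulfonate, via potassium enolate 17 (not isolated)
Conditions: KN(SiMe3)2, THF, −78 °C; PhN(SO2CF3)2, −78 → 0 °C
Reagents that add atoms: N-phenylbis(trifluoromethanesulfonimide), O=S(=O)(N(c1ccccc1)S(=O)(=O)C(F)(F)F)C(F)(F)F
Why: Kinetic deprotonation by the bulky amide base at low temperature should take a proton from the C3 methylene and not from the ring-fusion methine C5, and O-sulfonylation of the enolate (enol triflate formation) fixes the double bond at C3=C4 without epimerising C5.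

Step 11
Reactants: 18 (1S,5R,7S,10S)-10-(triethylsilyloxy)-15-norguaia-3,11-dien-4-yl trifluoromethanesulfonate
Product: 19 triethyl{[(1S,5R,7S,10S)-guaia-3,11-dien-10-yl]oxy}silane
Conditions: Me2CuLi (from MeLi and CuI), THF, −20 → 0 °C
Reagents that add atoms: lithium dimethylcuprate, [Li+].C[Cu-]C
Why: Coupling of the alkenyl triflate with the methylcuprate (substitution at the sp2 carbon) should replace the triflate by the C15 methyl group with the double bond kept at C3=C4.

Step 12
Reactants: 19 triethyl{[(1S,5R,7S,10S)-guaia-3,11-dien-10-yl]oxy}silane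
Product: 20 (1S,5R,7S,10S)-guaia-3,11-dien-10-ol
Conditions: Bu4NF, THF, 20–40 °C
Reagents that add atoms: none
Why: Fluoride-induced cleavage of the silyl ether should free the tertiary C10 alcohol under basic conditions that leave both alkenes and all stereocentres untouched.

Step 13
Reactants: 21 phenylpropiolic acid
Product: 22 3-phenylprop-2-ynoyl chloride
Conditions: (COCl)2, DMF (cat.), CH2Cl2, 0 → 20 °C
Reagents that add atoms: oxalyl chloride, O=C(Cl)C(=O)Cl
Why: Acid chloride formation through the chloroiminium species from DMF and oxalyl chloride should give an acylating agent that, unlike a (Z)-cinnamoyl chloride, has no alkene geometry to lose.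

Step 14
Reactants: 20 (1S,5R,7S,10S)-guaia-3,11-dien-10-ol; 22 3-phenylprop-2-ynoyl chloride
Product: 24 (1S,5R,7S,10S)-guaia-3,11-dien-10-yl 3-phenylprop-2-ynoate, via lithium alkoxide 23 (not isolated)
Conditions: n-BuLi, THF, −78 °C; then 22, −78 → 0 °C
Reagents that add atoms: none
Why: O-Acylation of the preformed lithium alkoxide by the acid chloride should esterify the hindered tertiary alcohol at the carbonyl carbon, with C10 untouched because its C–O bond is never broken.

Step 15
Reactants: 24 (1S,5R,7S,10S)-guaia-3,11-dien-10-yl 3-phenylprop-2-ynoate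
Product: 25 (1S,5R,7S,10S)-guaia-3,11-dien-10-yl (2Z)-3-phenylprop-2-enoate (target)
Conditions: H2 (1 atm), Pd/CaCO3 poisoned with Pb(OAc)2, quinoline, EtOAc, 20 °C
Reagents that add atoms: none
Why: cis-Semihydrogenation of the alkyne on lead-poisoned palladium (syn delivery of H2 on the catalyst surface) should give the (Z)-cinnamate, and with quinoline and one equivalent of hydrogen the isopropenyl and ring alkenes should be left alone.

Compound list
1 | (S)-linalool, (3S)-3,7-dimethylocta-1,6-dien-3-ol | CC(C)=CCC[C@](C)(O)C=C | starting material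
2 | {[(3S)-3,7-dimethylocta-1,6-dien-3-yl]oxy}(triethyl)silane | CC(C)=CCC[C@](C)(O[Si](CC)(CC)CC)C=C | intermediate
3 | {[(3S)-6-bromo-7-methoxy-3,7-dimethyloct-1-en-3-yl]oxy}(triethyl)silane (both C6 epimers) | COC(C)(C)C(Br)CC[C@](C)(O[Si](CC)(CC)CC)C=C | intermediate
4 | trichloroacetyl chloride | ClC(Cl)(Cl)C(Cl)=O | starting material
5 | 3-[(2S)-5-bromo-6-methoxy-6-methyl-2-(triethylsilyloxy)heptan-2-yl]-2,2-dichlorocyclobutan-1-one (epimers at ring C3 and at the C–Br carbon) | COC(C)(C)C(Br)CC[C@](C)(O[Si](CC)(CC)CC)C1CC(=O)C1(Cl)Cl | intermediate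
6 | 3-[(2S)-5-bromo-6-methoxy-6-methyl-2-(triethylsilyloxy)heptan-2-yl]cyclobutan-1-one (both C–Br epimers) | COC(C)(C)C(Br)CC[C@](C)(O[Si](CC)(CC)CC)C1CC(=O)C1 | intermediate
7 | 3-[(2S)-6-methyl-2-(triethylsilyloxy)hept-5-en-2-yl]cyclobutan-1-one | CC(C)=CCC[C@](C)(O[Si](CC)(CC)CC)C1CC(=O)C1 | intermediate
8 | triethyl({(2S)-6-methyl-2-[(1S)-3-(trimethylsilyloxy)cyclobut-2-en-1-yl]hept-5-en-2-yl}oxy)silane | CC(C)=CCC[C@](C)(O[Si](CC)(CC)CC)[C@H]1CC(O[Si](C)(C)C)=C1 | intermediate
9 | (2R,3R)-2-chloro-3-[(2S)-6-methyl-2-(triethylsilyloxy)hept-5-en-2-yl]cyclobutan-1-one | CC(C)=CCC[C@](C)(O[Si](CC)(CC)CC)[C@H]1CC(=O)[C@@H]1Cl | intermediate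
10 | (2R,3R)-2-chloro-3-[(2S)-6-methyl-2-(triethylsilyloxy)hept-5-en-2-yl]cyclopentan-1-one | CC(C)=CCC[C@](C)(O[Si](CC)(CC)CC)[C@H]1CCC(=O)[C@@H]1Cl | intermediate
11 | lithium (3S)-3-[(2S)-6-methyl-2-(triethylsilyloxy)hept-5-en-2-yl]cyclopent-1-en-1-olate | [Li+].CC(C)=CCC[C@](C)(O[Si](CC)(CC)CC)[C@H]1CCC([O-])=C1 | intermediate
12 | (2S,3S)-2-[(dimethylamino)methyl]-3-[(2S)-6-methyl-2-(triethylsilyloxy)hept-5-en-2-yl]cyclopentan-1-one | CC(C)=CCC[C@](C)(O[Si](CC)(CC)CC)[C@H]1CCC(=O)[C@@H]1CN(C)C | intermediate
13 | N,N,N-trimethyl-1-{(1S,2S)-2-[(2S)-6-methyl-2-(triethylsilyloxy)hept-5-en-2-yl]-5-oxocyclopentyl}methanaminium iodide | CC(C)=CCC[C@](C)(O[Si](CC)(CC)CC)[C@H]1CCC(=O)[C@@H]1C[N+](C)(C)C.[I-] | intermediate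
14 | (3S)-2-methylidene-3-[(2S)-6-methyl-2-(triethylsilyloxy)hept-5-en-2-yl]cyclopentan-1-one | CC(C)=CCC[C@](C)(O[Si](CC)(CC)CC)[C@H]1CCC(=O)C1=C | intermediate
15 | (1S,5S,7S,10S)-10-(triethylsilyloxy)-15-norguai-11-en-4-one (cis-fused) | C=C(C)[C@H]1CC[C@](C)(O[Si](CC)(CC)CC)[C@H]2CCC(=O)[C@H]2C1 | intermediate
16 | (1S,5R,7S,10S)-10-(triethylsilyloxy)-15-norguai-11-en-4-one (trans-fused; as an azulenone (3aS,4S,7S,8aR)-4-methyl-7-(prop-1-en-2-yl)-4-(triethylsilyloxy)octahydroazulen-1(2H)-one) | C=C(C)[C@H]1CC[C@](C)(O[Si](CC)(CC)CC)[C@H]2CCC(=O)[C@@H]2C1 | intermediate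
17 | potassium (1S,5R,7S,10S)-10-(triethylsilyloxy)-15-norguaia-3,11-dien-4-olate | [K+].C=C(C)[C@H]1CC[C@](C)(O[Si](CC)(CC)CC)[C@H]2CC=C([O-])[C@@H]2C1 | intermediate
18 | (1S,5R,7S,10S)-10-(triethylsilyloxy)-15-norguaia-3,11-dien-4-yl trifluoromethanesulfonate | C=C(C)[C@H]1CC[C@](C)(O[Si](CC)(CC)CC)[C@H]2CC=C(OS(=O)(=O)C(F)(F)F)[C@@H]2C1 | intermediate
19 | triethyl{[(1S,5R,7S,10S)-guaia-3,11-dien-10-yl]oxy}silane | C=C(C)[C@H]1CC[C@](C)(O[Si](CC)(CC)CC)[C@H]2CC=C(C)[C@@H]2C1 | intermediate
20 | (1S,5R,7S,10S)-guaia-3,11-dien-10-ol | C=C(C)[C@H]1CC[C@](C)(O)[C@H]2CC=C(C)[C@@H]2C1 | intermediate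
21 | phenylpropiolic acid | OC(=O)C#Cc1ccccc1 | starting material
22 | 3-phenylprop-2-ynoyl chloride | ClC(=O)C#Cc1ccccc1 | intermediate
23 | lithium (1S,5R,7S,10S)-guaia-3,11-dien-10-olate | [Li+].C=C(C)[C@H]1CC[C@](C)([O-])[C@H]2CC=C(C)[C@@H]2C1 | intermediate
24 | (1S,5R,7S,10S)-guaia-3,11-dien-10-yl 3-phenylprop-2-ynoate | C=C(C)[C@H]1CC[C@](C)(OC(=O)C#Cc2ccccc2)[C@H]2CC=C(C)[C@@H]2C1 | intermediate
25 | (1S,5R,7S,10S)-guaia-3,11-dien-10-yl (2Z)-3-phenylprop-2-enoate | C=C(C)[C@H]1CC[C@](C)(OC(=O)/C=C\c2ccccc2)[C@H]2CC=C(C)[C@@H]2C1 | target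

Total step count: 15. Longest linear sequence: 14 steps (steps 1–12, 14 and 15; step 13 is a one-step branch).

Steps most likely to fail

Step 9. The closure may lack facial selectivity at C7, or be diverted into hetero-Diels–Alder closure (enone oxygen to C11) or into chloride capture at C11. The fallback sets out from 14 and comes back at 16; it makes the same C6–C7 bond by an intramolecular Hosomi–Sakurai reaction. Ene-type allylic chlorination of the trisubstituted alkene of 14 with HOCl (Ca(OCl)2, CO2, CH2Cl2–H2O, 0 °C) should give the secondary allylic chloride (3S)-3-[(2S)-5-chloro-6-methyl-2-(triethylsilyloxy)hept-6-en-2-yl]-2-methylidenecyclopentan-1-one F1. Silylation with Me3SiSiMe3 and the zerovalent palladium complex Pd(PPh3)4 should then deliver the linear allylsilane (3S)-2-methylidene-3-[(2S)-6-methyl-2-(triethylsilyloxy)-7-(trimethylsilyl)hept-5-en-2-yl]cyclopentan-1-one F2. TiCl4 in CH2Cl2 at −78 °C should add C7 of the allylsilane to C6 with loss of silicon from C12, which leaves the isopropenyl group, and DBU equilibration at C5 returns the route at 16.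

Step 5. The chiral base may discriminate poorly between the two α-methylene groups, so that C1 forms with low selectivity. The fallback sets out from 5 and comes back at 12; it gives up reagent control and relies on separation. Diazomethane ring expansion of 5 (both ring epimers) should give 3-[(2S)-5-bromo-6-methoxy-6-methyl-2-(triethylsilyloxy)heptan-2-yl]-2,2-dichlorocyclopentan-1-one F3. Me2CuLi should reduce one C–Cl bond to lithium 3-[(2S)-5-bromo-6-methoxy-6-methyl-2-(triethylsilyloxy)heptan-2-yl]-2-chlorocyclopent-1-en-1-olate F4, which CH2=NMe2+ I− aminomethylates to 3-[(2S)-5-bromo-6-methoxy-6-methyl-2-(triethylsilyloxy)heptan-2-yl]-2-chloro-2-[(dimethylamino)methyl]cyclopentan-1-one F5. Zn and NH4Cl in EtOH at reflux then remove the second chlorine and reopen the bromo ether, giving 12 together with its diastereomer (2R,3R)-2-[(dimethylamino)methyl]-3-[(2S)-6-methyl-2-(triethylsilyloxy)hept-5-en-2-yl]cyclopentan-1-one F6. The two are separated by chromatography, and 12 is quaternised and eliminated as in step 8.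

Step 3. The cycloaddition may be slow at the hindered vinyl group, and zinc may attack the bromo ether before the ketene has added. The fallback sets out from 2 and comes back at 7; it uses a zinc-free keteniminium cycloaddition on a dibromide-masked substrate. Br2 with pyridine in CH2Cl2 at −78 °C should add only to the trisubstituted alkene to give {[(3S)-6,7-dibromo-3,7-dimethyloct-1-en-3-yl]oxy}(triethyl)silane F7. The keteniminium salt made from N,N-dimethylacetamide, (CF3SO2)2O and 2,4,6-collidine in ClCH2CH2Cl should add to the vinyl group to give N-{3-[(2S)-5,6-dibromo-6-methyl-2-(triethylsilyloxy)heptan-2-yl]cyclobutylidene}-N-methylmethanaminium trifluoromethanesulfonate F8. Aqueous NaHCO3 hydrolyses it to 3-[(2S)-5,6-dibromo-6-methyl-2-(triethylsilyloxy)heptan-2-yl]cyclobutan-1-one F9, and Zn in AcOH removes both bromine atoms to return the route at 7.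

Further compounds
F1 | step 9 | (3S)-3-[(2S)-5-chloro-6-methyl-2-(triethylsilyloxy)hept-6-en-2-yl]-2-methylidenecyclopentan-1-one (both C–Cl epimers) | C=C(C)C(Cl)CC[C@](C)(O[Si](CC)(CC)CC)[C@H]1CCC(=O)C1=C
F2 | step 9 | (3S)-2-methylidene-3-[(2S)-6-methyl-2-(triethylsilyloxy)-7-(trimethylsilyl)hept-5-en-2-yl]cyclopentan-1-one (E and Z) | C[Si](C)(C)CC(C)=CCC[C@](C)(O[Si](CC)(CC)CC)[C@H]1CCC(=O)C1=C
F3 | step 5 | 3-[(2S)-5-bromo-6-methoxy-6-methyl-2-(triethylsilyloxy)heptan-2-yl]-2,2-dichlorocyclopentan-1-one | COC(C)(C)C(Br)CC[C@](C)(O[Si](CC)(CC)CC)C1CCC(=O)C1(Cl)Cl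
F4 | step 5 | lithium 3-[(2S)-5-bromo-6-methoxy-6-methyl-2-(triethylsilyloxy)heptan-2-yl]-2-chlorocyclopent-1-en-1-olate | [Li+].COC(C)(C)C(Br)CC[C@](C)(O[Si](CC)(CC)CC)C1CCC([O-])=C1Cl
F5 | step 5 | 3-[(2S)-5-bromo-6-methoxy-6-methyl-2-(triethylsilyloxy)heptan-2-yl]-2-chloro-2-[(dimethylamino)methyl]cyclopentan-1-one | COC(C)(C)C(Br)CC[C@](C)(O[Si](CC)(CC)CC)C1CCC(=O)C1(Cl)CN(C)C
F6 | step 5 | (2R,3R)-2-[(dimethylamino)methyl]-3-[(2S)-6-methyl-2-(triethylsilyloxy)hept-5-en-2-yl]cyclopentan-1-one | CC(C)=CCC[C@](C)(O[Si](CC)(CC)CC)[C@@H]1CCC(=O)[C@H]1CN(C)C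
F7 | step 3 | {[(3S)-6,7-dibromo-3,7-dimethyloct-1-en-3-yl]oxy}(triethyl)silane | CC(C)(Br)C(Br)CC[C@](C)(O[Si](CC)(CC)CC)C=C
F8 | step 3 | N-{3-[(2S)-5,6-dibromo-6-methyl-2-(triethylsilyloxy)heptan-2-yl]cyclobutylidene}-N-methylmethanaminium trifluoromethanesulfonate | CC(C)(Br)C(Br)CC[C@](C)(O[Si](CC)(CC)CC)C1CC(=[N+](C)C)C1.[O-]S(=O)(=O)C(F)(F)F
F9 | step 3 | 3-[(2S)-5,6-dibromo-6-methyl-2-(triethylsilyloxy)heptan-2-yl]cyclobutan-1-one | CC(C)(Br)C(Br)CC[C@](C)(O[Si](CC)(CC)CC)C1CC(=O)C1
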